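(All runs were computed with made-up constants.)

The product in the flask at 6.0 min was what had dissolved by then, less what still stood in solution or trapped, so I needed these two amounts from the runs.

| flask | solid substrate | reagent | capture agent | remark | time |
|---|---|---|---|---|---|
| Thursday's | 0.11 M | 1 equiv (fed, over 10 s) | 0.017 M | run made earlier |  |
| Sunday's | 0.26 M | 1 equiv (fed, over 10 s) | 0.017 M | run made earlier |  |
| flask | 0.17 M | 1.00 equiv (fed, over 10 s) | 0.0170 M |  | 6.0 min |

| run | time / min | product / % | trapped intermediate / % | intermediate B / % | starting material / % | intermediate C / % | solid substrate / % | intermediate A / % |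
|---|---|---|---|---|---|---|---|---|
| Thursday's | 0.417 | 0 | 0 | 1 | 8 | 0 | 86 | 4 |
| Thursday's | 1.33 | 6 | 3 | 7 | 13 | 1 | 63 | 4 |
| Thursday's | 2.00 | 16 | 10 | 7 | 10 | 4 | 52 | 4 |
| Thursday's | 3.00 | 21 | 13 | 8 | 14 | 1 | 37 | 5 |
| Thursday's | 5.00 | 41 | 15 | 9 | 17 | 9 | 8 | 4 |
| Thursday's | 6.00 | 48 | 16 | 10 | 13 | 9 | 0 | 3 |
| Sunday's | 0.417 | 0 | 2 | 1 | 3 | 1 | 96 | 2 |
| Sunday's | 1.33 | 6 | 1 | 2 | 8 | 2 | 83 | 1 |
| Sunday's | 2.00 | 12 | 4 | 1 | 3 | 1 | 77 | 6 |
| Sunday's | 3.00 | 18 | 4 | 2 | 7 | 1 | 67 | 5 |
| Sunday's | 5.00 | 34 | 6 | 2 | 4 | 3 | 47 | 3 |
| Sunday's | 6.00 | 41 | 8 | 4 | 5 | 3 | 37 | 3 |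

(readings scatter by 1.5 percentage points)

- solid, in amounts per volume of the solution: solid substrate
- at the start none of the solid substrate is in solution
- starting material means what is dissolved; the solid is not counted in it

* the largest share of what was charged as solid substrate, at 6.0 min belongs to (trapped intermediate / intermediate C / product / intermediate B / intermediate A / starting material)
* the largest share itself, whichever of these holds it, in percent of the solid substrate charged

The first amount, D, is what had dissolved by time t, and I wrote it D = r t, with r the dissolving rate in M per minute. Solid fell in a nearly straight line (roughly zero-order), so a steady rate integrates to this closed form. From the first reading to the last with solid still standing, Thursday's run lost 0.0187 M min⁻¹ and Sunday's lost 0.0275 M min⁻¹. Interpolating by charge, I took 0.0222 M min⁻¹ as r, the dissolving rate, for the flask. That gave D = 0.133 M.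

The second amount, the holdup H, is the sum of starting material, intermediates A, B and C, and trapped intermediate. At 6.00 min it read 0.0561 M on Thursday and 0.0598 M on Sunday, so I took 0.0580 M. The ratio H/D was 43.6%, which left product at 44.3% of the charge.

The forecast said product at 46%, holding that “Dissolution is the controlling step”; my figure was lower.

The flask gave product at 44.1%.

    intermediate B ⇌ intermediate C (K = 1.20, k = 0.00920 s⁻¹)
    solid substrate ⇌ starting material, rate k2*(cs2 - [starting material]) while solid is left; crystals form when [starting material] > cs2 (solubility = 26.0 mM, k = 0.0330 s⁻¹)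
    starting material ⇌ intermediate B (K = 0.550, k = 0.0240 s⁻¹)
    starting material + reagent → intermediate A (k = 0.120 L mol⁻¹ s⁻¹)
    intermediate A → product (k = 0.0400 s⁻¹)
    capture agent + intermediate B → trapped intermediate (k = 2.20 L mol⁻¹ s⁻¹)

In the flask, solid still stood at 21.7% at 6.00 min, so dissolving was still running, with net turnover 78.3% against the 78.4% from r. Alongside it, the step from intermediate A to product had done half of its turnover up to 6.0 min by 3.21 min, and by 6.00 min capture agent stood at 0.912% of its charge. For the neighbour flask charged with 0.043 M, r carried over unchanged gave the solid a reckoned life of 1.94 min, shorter than 6.0 min, and that flask held 0% solid at 6.00 min.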